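**Retrosynthetic overview** (ring atoms follow the spiro[5.5]undecane numbering of the target: C1 bears =CH2, C4 is CHBr, C5 is CMe2, C6 is the spiro carbon, C8 is CHBr, C9 is C(Me)Cl, C11 is the CH2 on C6 in the arm without bromine)

1. The target comes from methylenation of the C1 ketone of a spiro ketone.
2. Ring B is closed last by the C6–C11 bond: a C6 enolate, released by loss of CO2, alkylates a primary C11–Br and sets the spiro centre. This is possible because C1 of ring A is carried as a ketone and C6 carries a carboxyl group, so C6 is the α-carbon of a β-keto acid that can only give the C1=C6 enolate.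
3. Ring A is closed before that by the C5–C6 bond: silver(I) ionises a tertiary bromide next to the C4 bromide to a bromonium ion, which the enol carbon of a β-keto ester captures.
4. The acyclic β-keto ester comes from allyl acetoacetate (C2, C1, C6) and two primary triflates, each made by a catalytic enantioselective dihalogenation of an allylic alcohol: prenol (C3–C5, dibromide) and (Z)-3-methylpent-2-ene-1,5-diol from 4-methyl-5,6-dihydro-2H-pyran-2-one (C7–C11, bromochloride).
5. Ring order: ring A (C1–C6) first, ring B (C6–C11) second.

Key step: step 11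

Assumptions: in steps 1 and 5 the enantiomer of the Schiff-base ligand is the one that gives the stated configuration, and 4-methyl-5,6-dihydro-2H-pyran-2-one is taken as a purchasable starting material.

**Route**

Step 1
Reactants: 1 3-methylbut-2-en-1-ol (prenol)
Product: 2 (R)-2,3-dibromo-3-methylbutan-1-ol
Conditions: NBS, BrTi(OiPr)3, chiral tridentate Schiff-base ligand (20 mol %), hexanes, −20 °C
Reagents that add atoms: N-bromosuccinimide O=C1CCC(=O)N1Br; bromotitanium triisopropoxide CC(C)O[Ti](Br)(OC(C)C)OC(C)C
Why: Titanium-alkoxide-directed catalytic enantioselective dibromination of an allylic alcohol (anti addition, Br+ from NBS, bromide delivered from titanium) should set C2 as R under ligand control.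

Step 2
Reactants: 2 (R)-2,3-dibromo-3-methylbutan-1-ol
Product: 3 (R)-2,3-dibromo-3-methylbutyl trifluoromethanesulfonate
Conditions: Tf2O, 2,6-lutidine, CH2Cl2, −78 °C, used crude
Reagents that add atoms: triflic anhydride O=S(=O)(OS(=O)(=O)C(F)(F)F)C(F)(F)F
Why: O-Triflation of the primary alcohol with a hindered pyridine base at low temperature should leave the C–Br bonds and the stereocentre untouched.

Step 3
Reactants: 4 allyl acetoacetate; 3 (R)-2,3-dibromo-3-methylbutyl trifluoromethanesulfonate
Product: 6 allyl (6R)-6,7-dibromo-7-methyl-3-oxooctanoate, via acetoacetate dianion 5 (not isolated)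
Conditions: NaH, THF, 0 °C; n-BuLi, 0 °C; then 3, −78 → −40 °C; AcOH quench
Reagents that add atoms: none
Why: γ-Alkylation of the acetoacetate dianion, whose terminal carbanion should displace the primary triflate by SN2 at −78 °C far faster than any attack at the hindered secondary or tertiary bromide, so the stereocentre is carried through.

Step 4
Reactants: 7 4-methyl-5,6-dihydro-2H-pyran-2-one
Product: 8 (2Z)-3-methylpent-2-ene-1,5-diol
Conditions: DIBAL-H (3 equiv), CH2Cl2, −78 → 0 °C; Rochelle salt work-up
Reagents that add atoms: none
Why: 1,2-Reduction of the α,β-unsaturated lactone should give the diol, with the Z geometry inherited from the ring.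

Step 5
Reactants: 8 (2Z)-3-methylpent-2-ene-1,5-diol
Product: 9 (2S,3S)-2-bromo-3-chloro-3-methylpentane-1,5-diol
Conditions: NBS, ClTi(OiPr)3 (2.2 equiv), chiral tridentate Schiff-base ligand (20 mol %), hexanes/CH2Cl2, −20 °C
Reagents that add atoms: N-bromosuccinimide O=C1CCC(=O)N1Br; chlorotitanium triisopropoxide CC(C)O[Ti](Cl)(OC(C)C)OC(C)C
Why: Titanium-alkoxide-directed catalytic enantioselective bromochlorination of the allylic alcohol, by anti addition across the Z alkene with Br at C2 and titanium-delivered chloride at the tertiary C3, should set both stereocentres under ligand control while the remote hydroxyl is a spectator titanate.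

Step 6
Reactants: 9 (2S,3S)-2-bromo-3-chloro-3-methylpentane-1,5-diol
Product: 10 (2S,3S)-2,5-dibromo-3-chloro-3-methylpentan-1-ol
Conditions: CBr4, PPh3 (1.05 equiv each), CH2Cl2, −20 °C
Reagents that add atoms: carbon tetrabromide BrC(Br)(Br)Br
Why: Appel bromination should select the unhindered C5 hydroxyl, because the C1 hydroxyl is β-branched and inductively deactivated by the C2 bromine; no stereocentre is involved.

Step 7
Reactants: 10 (2S,3S)-2,5-dibromo-3-chloro-3-methylpentan-1-ol
Product: 11 (2S,3S)-2,5-dibromo-3-chloro-3-methylpentyl trifluoromethanesulfonate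
Conditions: Tf2O, 2,6-lutidine, CH2Cl2, −78 °C, used crude
Reagents that add atoms: triflic anhydride O=S(=O)(OS(=O)(=O)C(F)(F)F)C(F)(F)F
Why: O-Triflation of the remaining primary alcohol at low temperature should not disturb the halides or the stereocentres.

Step 8
Reactants: 6 allyl (6R)-6,7-dibromo-7-methyl-3-oxooctanoate; 11 (2S,3S)-2,5-dibromo-3-chloro-3-methylpentyl trifluoromethanesulfonate
Product: 13 allyl (6R)-6,7-dibromo-2-[(2S,3S)-2,5-dibromo-3-chloro-3-methylpentyl]-7-methyl-3-oxooctanoate (C2 epimers), via sodium enolate 12 (not isolated)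
Conditions: NaH (1.0 equiv), THF, 0 °C; then 11, −40 → 0 °C
Reagents that add atoms: none
Why: C-Alkylation of the stabilised β-keto ester enolate (sodium counter-ion in THF favours carbon) by the primary triflate, which should react at −40 °C orders of magnitude faster than the primary bromide kept for step 11; the new stereocentre forms unselectively and is erased later.

Step 9
Reactants: 13 allyl (6R)-6,7-dibromo-2-[(2S,3S)-2,5-dibromo-3-chloro-3-methylpentyl]-7-methyl-3-oxooctanoate
Product: 14 allyl (3R)-3-bromo-1-[(2S,3S)-2,5-dibromo-3-chloro-3-methylpentyl]-2,2-dimethyl-6-oxocyclohexane-1-carboxylate (C1 epimers)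
Conditions: AgOTf (1.1 equiv), 2,6-di-tert-butyl-4-methylpyridine (1.2 equiv), (CF3)2CHOH/CH2Cl2 1:4, −40 → −10 °C
Reagents that add atoms: none
Why: Silver-assisted ionisation of the tertiary C–Br bond, anchimerically assisted by the adjacent secondary bromine, should give a bromonium ion of unchanged configuration that the β-keto ester enol carbon opens at the tertiary terminus in a chair-like six-ring closure (halonium-initiated cation–enol cyclization from an enantioenriched vicinal dihalide), the tertiary bromide ionising far faster than the side-chain tertiary chloride; the bromine-bearing ring carbon stays R and the configuration of the new quaternary carbon is irrelevant because step 11 erases it.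

Step 10
Reactants: 14 allyl (3R)-3-bromo-1-[(2S,3S)-2,5-dibromo-3-chloro-3-methylpentyl]-2,2-dimethyl-6-oxocyclohexane-1-carboxylate
Product: 15 (3R)-3-bromo-1-[(2S,3S)-2,5-dibromo-3-chloro-3-methylpentyl]-2,2-dimethyl-6-oxocyclohexane-1-carboxylic acid (C1 epimers)
Conditions: Pd(PPh3)4 (3 mol %), p-toluenesulfinic acid (1.1 equiv), CH2Cl2, 0 °C; cold work-up, used at once
Reagents that add atoms: none
Why: Palladium(0)-catalysed deallylation with a sulfinic acid as allyl acceptor should cleave only the allyl ester through a π-allyl complex under neutral, non-basic conditions, so the quaternary β-keto acid forms without retro-Claisen cleavage and is kept cold to avoid premature loss of CO2.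

Step 11
Reactants: 15 (3R)-3-bromo-1-[(2S,3S)-2,5-dibromo-3-chloro-3-methylpentyl]-2,2-dimethyl-6-oxocyclohexane-1-carboxylic acid
Product: 18 (4R,6R,8S,9S)-4,8-dibromo-9-chloro-5,5,9-trimethylspiro[5.5]undecan-1-one, via sodium carboxylate 16 (not isolated), via sodium enolate 17 (not isolated)
Conditions: NaH (0.98 equiv), THF, −20 °C; then DMF, 15-crown-5, 0 → 35 °C, 0.01 M
Reagents that add atoms: none
Why: Proposed new method: NaH converts the β-keto acid into its sodium carboxylate, which in a dipolar aprotic medium should lose CO2 (the reverse of enolate carboxylation; closest known reaction types are Krapcho-type dealkoxycarbonylation, palladium decarboxylative enolate generation and the classical base-mediated spiroalkylation of 2-(ω-haloalkyl)cyclohexanones) to release the tetrasubstituted C1=C6 enolate regiospecifically, with no enolate ever formed towards C2. The enolate carbon C6 then displaces the primary bromide at C11 in a 6-exo-tet SN2 closure of ring B, which forms the C6–C11 bond and the spiro quaternary centre. C6 is controlled by the chair-like transition state of the forming ring, in which C8–Br and C9–Cl are equatorial and the bulky C5 (CMe2) arm of the enolate is pseudo-equatorial. In ring A this is axial attack on the enolate anti to the pseudo-axial C5 methyl with C4–Br equatorial, so the two preferences reinforce each other. The step needs C- over O-alkylation and six- over three-membered ring closure onto the secondary bromides at C4 and C8: O-alkylation would need an eight-membered ring, and both secondary bromides are flanked by fully substituted carbons whereas C11 is an unhindered primary carbon.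

Step 12
Reactants: 18 (4R,6R,8S,9S)-4,8-dibromo-9-chloro-5,5,9-trimethylspiro[5.5]undecan-1-one
Product: 19 (4R,6S,8S,9S)-4,8-dibromo-9-chloro-5,5,9-trimethyl-1-methylidenespiro[5.5]undecane
Conditions: Cp2TiMe2 (3 equiv), toluene/THF, 65 °C, dark
Reagents that add atoms: dimethyltitanocene [CH3-].[CH3-].[Ti+4].c1cc[cH-]c1.c1cc[cH-]c1
Why: Petasis methylenation, in which the non-basic titanium methylidene formed thermally should olefinate the hindered, enolisable ketone through an oxatitanacyclobutane without loss of HBr or HCl and without touching any stereocentre (the C6 descriptor changes from R to S only because the CIP priorities change).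

**Compound list**

1 | 3-methylbut-2-en-1-ol (prenol) | CC(C)=CCO | starting material
2 | (R)-2,3-dibromo-3-methylbutan-1-ol | OC[C@@H](Br)C(C)(C)Br | intermediate
3 | (R)-2,3-dibromo-3-methylbutyl trifluoromethanesulfonate | O=S(=O)(OC[C@@H](Br)C(C)(C)Br)C(F)(F)F | intermediate
4 | allyl acetoacetate (prop-2-en-1-yl 3-oxobutanoate) | CC(=O)CC(=O)OCC=C | starting material
5 | sodium lithium dianion of allyl acetoacetate | C=C([O-])C=C([O-])OCC=C.[Na+].[Li+] | intermediate
6 | allyl (6R)-6,7-dibromo-7-methyl-3-oxooctanoate | C=CCOC(=O)CC(=O)CC[C@@H](Br)C(C)(C)Br | intermediate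
7 | 4-methyl-5,6-dihydro-2H-pyran-2-one | CC1=CC(=O)OCC1 | starting material
8 | (2Z)-3-methylpent-2-ene-1,5-diol | OC/C=C(C)\CCO | intermediate
9 | (2S,3S)-2-bromo-3-chloro-3-methylpentane-1,5-diol | OCC[C@](C)(Cl)[C@@H](Br)CO | intermediate
10 | (2S,3S)-2,5-dibromo-3-chloro-3-methylpentan-1-ol | BrCC[C@](C)(Cl)[C@@H](Br)CO | intermediate
11 | (2S,3S)-2,5-dibromo-3-chloro-3-methylpentyl trifluoromethanesulfonate | BrCC[C@](C)(Cl)[C@@H](Br)COS(=O)(=O)C(F)(F)F | intermediate
12 | sodium enolate of 6 | [Na+].C=CCOC(=O)C=C([O-])CC[C@@H](Br)C(C)(C)Br | intermediate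
13 | allyl (6R)-6,7-dibromo-2-[(2S,3S)-2,5-dibromo-3-chloro-3-methylpentyl]-7-methyl-3-oxooctanoate (C2 epimers) | C=CCOC(=O)C(C[C@H](Br)[C@@](C)(Cl)CCBr)C(=O)CC[C@@H](Br)C(C)(C)Br | intermediate
14 | allyl (3R)-3-bromo-1-[(2S,3S)-2,5-dibromo-3-chloro-3-methylpentyl]-2,2-dimethyl-6-oxocyclohexane-1-carboxylate (C1 epimers) | C=CCOC(=O)C1(C[C@H](Br)[C@@](C)(Cl)CCBr)C(=O)CC[C@@H](Br)C1(C)C | intermediate
15 | (3R)-3-bromo-1-[(2S,3S)-2,5-dibromo-3-chloro-3-methylpentyl]-2,2-dimethyl-6-oxocyclohexane-1-carboxylic acid (C1 epimers) | OC(=O)C1(C[C@H](Br)[C@@](C)(Cl)CCBr)C(=O)CC[C@@H](Br)C1(C)C | intermediate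
16 | sodium salt of 15 | [Na+].[O-]C(=O)C1(C[C@H](Br)[C@@](C)(Cl)CCBr)C(=O)CC[C@@H](Br)C1(C)C | intermediate
17 | sodium (4R)-4-bromo-2-[(2S,3S)-2,5-dibromo-3-chloro-3-methylpentyl]-3,3-dimethylcyclohex-1-en-1-olate | [Na+].[O-]C1=C(C[C@H](Br)[C@@](C)(Cl)CCBr)C(C)(C)[C@H](Br)CC1 | intermediate
18 | (4R,6R,8S,9S)-4,8-dibromo-9-chloro-5,5,9-trimethylspiro[5.5]undecan-1-one | O=C1CC[C@@H](Br)C(C)(C)[C@]12CC[C@](C)(Cl)[C@@H](Br)C2 | intermediate
19 | (4R,6S,8S,9S)-4,8-dibromo-9-chloro-5,5,9-trimethyl-1-methylidenespiro[5.5]undecane | C=C1CC[C@@H](Br)C(C)(C)[C@]12CC[C@](C)(Cl)[C@@H](Br)C2 | target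

Total step count: 12. Longest linear sequence: 9 steps (steps 4 to 12, from 7).

**Steps most likely to fail**

Step 11 (proposed new method). The sodium carboxylate may lose CO2 too slowly, the enolate may be protonated before ring closure, or three-membered ring closure onto a secondary bromide may compete with the six-membered closure. The fallback sets out from 15 and uses known chemistry: neutral thermal decarboxylation in toluene at 60 °C should give (4R)-4-bromo-2-[(2S,3S)-2,5-dibromo-3-chloro-3-methylpentyl]-3,3-dimethylcyclohexan-1-one F1. Classical spiroalkylation of this 2-(ω-bromoalkyl)cyclohexanone with KOtBu in t-BuOH/THF at 0 °C, where the enolates equilibrate and only the C6 enolate can close a six-membered ring, comes back to the route at 18.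

Step 9. The side-chain tertiary chloride may ionise in competition, or the bromonium ion may be captured by the ketone oxygen instead of the enol carbon. The fallback sets out from 6 and closes ring A before the second halogenated fragment is present: the same silver-assisted cyclization on 6 should give allyl (3R)-3-bromo-2,2-dimethyl-6-oxocyclohexane-1-carboxylate F2. C-Alkylation of the sodium enolate of F2 with triflate 11 (NaH, THF/DMPU, −20 °C) comes back to the route at 14.

Step 8. The ambident enolate may be O-alkylated by the hard triflate, or proton transfer to the product may be followed by three-membered ring closure onto the neighbouring C–Br bond. The fallback sets out from 11 and 3 and builds the β-keto ester by acylation instead of alkylation. The lithium enolate of allyl acetate is alkylated with 11 to allyl (4S,5S)-4,7-dibromo-5-chloro-5-methylheptanoate F3. The lithium enolate of N-methoxy-N-methylacetamide is alkylated with 3 to (4R)-4,5-dibromo-N-methoxy-N,5-dimethylhexanamide F4. Claisen-type acylation of the lithium enolate of F3 (LDA, 2 equiv, −78 °C) with F4 comes back to the route at 13.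

**Further compounds**

F1 | step 11 | (4R)-4-bromo-2-[(2S,3S)-2,5-dibromo-3-chloro-3-methylpentyl]-3,3-dimethylcyclohexan-1-one | O=C1CC[C@@H](Br)C(C)(C)C1C[C@H](Br)[C@@](C)(Cl)CCBr
F2 | step 9 | allyl (3R)-3-bromo-2,2-dimethyl-6-oxocyclohexane-1-carboxylate | C=CCOC(=O)C1C(=O)CC[C@@H](Br)C1(C)C
F3 | step 8 | allyl (4S,5S)-4,7-dibromo-5-chloro-5-methylheptanoate | C=CCOC(=O)CC[C@H](Br)[C@@](C)(Cl)CCBr
F4 | step 8 | (4R)-4,5-dibromo-N-methoxy-N,5-dimethylhexanamide | CON(C)C(=O)CC[C@@H](Br)C(C)(C)Br
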